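**Retrosynthetic overview** (germacrane numbering: lactone O on C6, ring fusion C7, C11‑Me, C12=O, free OH on C9, ester on C3)
1. Target ⇐ C9 ketone (last‑step CBS reduction) and C3 ester made by Mitsunobu inversion of a (3R)‑alcohol; γ‑lactone ⇐ γ‑hydroxy acid (C6‑OH + C12 acid).
2. Key step: the ten‑membered (1(10)Z,4E)‑dienone ⇐ anionic oxy‑Cope ring expansion of a trans‑1,2‑dialkenyl‑cyclohex‑2‑enol. It breaks C4–C9, makes C6–C7, sets C6/C7 and the 4E alkene through one chair, and the 1(10)Z alkene is the old cyclohexene.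
3. Carbinol ⇐ carvone‑derived cyclohexenone with a quaternary carbon (Me, (E)‑silyloxyvinyl) + Roche‑ester‑derived (E)‑vinyllithium carrying C11.
4. Ring order: cyclohexenone (chiral pool) → ten‑membered carbocycle (step 12) → γ‑lactone (step 15).

Assumption: (R)‑(−)‑carvone, methyl (S)‑3‑hydroxy‑2‑methylpropanoate and (R)‑2‑methylbutanoic acid are bought as single enantiomers; LDA is used as a commercial solution.

**Step 1**
Reactants: 1 (R)‑(−)‑carvone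
Product: 4 (R)‑5‑acetoxy‑2‑methylcyclohex‑2‑en‑1‑one, via methoxy hydroperoxide 2 (not isolated), via peracetate 3 (not isolated)
Conditions: O3, MeOH/CH2Cl2, −78 °C; then Ac2O, Et3N, DMAP, CH2Cl2, 0 → 40 °C
Reagents that add atoms: ozone [O-][O+]=O; methanol CO
Why: Ozonolysis cleaves only the electron‑rich isopropenyl alkene, and the acetylated α‑methoxy hydroperoxide undergoes Criegee rearrangement with retentive migration of the ring carbon to oxygen, so the carvone stereocentre becomes the (R)‑acetate.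

**Step 2**
Reactants: 4 (R)‑5‑acetoxy‑2‑methylcyclohex‑2‑en‑1‑one
Product: 5 (R)‑5‑hydroxy‑2‑methylcyclohex‑2‑en‑1‑one
Conditions: K2CO3 (0.2 equiv), MeOH, 0 °C
Reagents that add atoms: none
Why: Catalytic transesterification (methanolysis) frees the alcohol, and the low temperature avoids β‑elimination to the cresol.

**Step 3**
Reactants: 5 (R)‑5‑hydroxy‑2‑methylcyclohex‑2‑en‑1‑one
Product: 6 (R)‑5‑[(tert‑butyldimethylsilyl)oxy]‑2‑methylcyclohex‑2‑en‑1‑one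
Conditions: TBSCl, imidazole, DMF, 0 → 25 °C
Reagents that add atoms: tert‑butyldimethylsilyl chloride C[Si](C)(Cl)C(C)(C)C
Why: Standard silyl ether protection; the OTBS group is the stereocontrol element for steps 4, 5 and 11.

**Step 4**
Reactants: 6 (R)‑5‑[(tert‑butyldimethylsilyl)oxy]‑2‑methylcyclohex‑2‑en‑1‑one
Product: 8 (5R,6S)‑6‑allyl‑5‑[(tert‑butyldimethylsilyl)oxy]‑2‑methylcyclohex‑2‑en‑1‑one, via lithium enolate 7 (not isolated)
Conditions: LDA, THF, −78 °C; allyl bromide, DMPU, −78 → −40 °C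
Reagents that add atoms: allyl bromide C=CCBr
Why: Kinetic α′‑enolate alkylation in which allyl bromide enters anti to the neighbouring OTBS group, giving the trans product.

**Step 5**
Reactants: 8 (5R,6S)‑6‑allyl‑5‑[(tert‑butyldimethylsilyl)oxy]‑2‑methylcyclohex‑2‑en‑1‑one
Product: 10 (5R,6R)‑6‑allyl‑5‑[(tert‑butyldimethylsilyl)oxy]‑2,6‑dimethylcyclohex‑2‑en‑1‑one, via lithium enolate 9 (not isolated)
Conditions: LDA, THF, −78 °C; MeI, DMPU, −78 → −30 °C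
Reagents that add atoms: iodomethane CI
Why: Second kinetic enolate alkylation; MeI again attacks anti to the pseudo‑axial OTBS, so methyl ends trans and allyl cis to OTBS, fixing the quaternary (6R) centre whose chirality is later relayed to C6/C7 of the target.

**Step 6**
Reactants: 10 (5R,6R)‑6‑allyl‑5‑[(tert‑butyldimethylsilyl)oxy]‑2,6‑dimethylcyclohex‑2‑en‑1‑one
Product: 12 2‑[(1R,6R)‑6‑[(tert‑butyldimethylsilyl)oxy]‑1,3‑dimethyl‑2‑oxocyclohex‑3‑en‑1‑yl]acetaldehyde, via diol 11 (not isolated)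
Conditions: OsO4 (2 mol %), NaIO4 (4 equiv), 2,6‑lutidine, dioxane/H2O, 25 °C
Reagents that add atoms: osmium tetroxide O=[Os](=O)(=O)=O (oxygen carrier); sodium periodate [Na+].[O-][I](=O)(=O)=O (terminal oxidant)
Why: Lemieux–Johnson cleavage; the monosubstituted terminal alkene is dihydroxylated far faster than the electron‑poor trisubstituted enone alkene, and periodate cleaves the diol.

**Step 7**
Reactants: 12 2‑[(1R,6R)‑6‑[(tert‑butyldimethylsilyl)oxy]‑1,3‑dimethyl‑2‑oxocyclohex‑3‑en‑1‑yl]acetaldehyde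
Product: 13 (5R,6R)‑5‑[(tert‑butyldimethylsilyl)oxy]‑2,6‑dimethyl‑6‑[(E)‑2‑[(triisopropylsilyl)oxy]ethenyl]cyclohex‑2‑en‑1‑one
Conditions: TIPSOTf (1.1 equiv), Et3N, CH2Cl2, −78 → 0 °C
Reagents that add atoms: triisopropylsilyl triflate CC(C)[Si](C(C)C)(C(C)C)OS(=O)(=O)C(F)(F)F
Why: Soft enolisation of the aldehyde (the ketone has no α‑hydrogen); with a quaternary β‑carbon both the kinetic and the thermodynamic preference should be for the (E)‑silyl enol ether, and any Z isomer is removed on Et3N‑deactivated silica.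

**Step 8**
Reactants: 14 methyl (S)‑3‑hydroxy‑2‑methylpropanoate
Product: 15 methyl (S)‑3‑[(tert‑butyldimethylsilyl)oxy]‑2‑methylpropanoate
Conditions: TBSCl, imidazole, CH2Cl2, 25 °C
Reagents that add atoms: tert‑butyldimethylsilyl chloride C[Si](C)(Cl)C(C)(C)C
Why: Standard silyl protection of the primary alcohol, which later becomes the lactone carbonyl carbon.

**Step 9**
Reactants: 15 methyl (S)‑3‑[(tert‑butyldimethylsilyl)oxy]‑2‑methylpropanoate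
Product: 16 (S)‑3‑[(tert‑butyldimethylsilyl)oxy]‑2‑methylpropanal
Conditions: DIBAL‑H (1.05 equiv), CH2Cl2, −78 °C; Rochelle salt work‑up
Reagents that add atoms: none
Why: Partial ester reduction through the stable tetrahedral aluminium hemiacetal at −78 °C; the aldehyde is used crude to avoid α‑epimerisation.

**Step 10**
Reactants: 16 (S)‑3‑[(tert‑butyldimethylsilyl)oxy]‑2‑methylpropanal
Product: 17 (R,E)‑tert‑butyl[(4‑iodo‑2‑methylbut‑3‑en‑1‑yl)oxy]dimethylsilane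
Conditions: CrCl2 (6 equiv), CHI3 (2 equiv), THF/dioxane, 0 → 25 °C
Reagents that add atoms: iodoform IC(I)I
Why: Takai olefination gives the (E)‑vinyl iodide under non‑basic conditions that leave the α‑stereocentre (the future lactone α‑carbon) intact.

**Step 11**
Reactants: 17 (R,E)‑tert‑butyl[(4‑iodo‑2‑methylbut‑3‑en‑1‑yl)oxy]dimethylsilane; 13 (5R,6R)‑5‑[(tert‑butyldimethylsilyl)oxy]‑2,6‑dimethyl‑6‑[(E)‑2‑[(triisopropylsilyl)oxy]ethenyl]cyclohex‑2‑en‑1‑one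
Product: 19 (1S,5R,6R)‑5‑[(tert‑butyldimethylsilyl)oxy]‑1‑[(1E,3R)‑4‑[(tert‑butyldimethylsilyl)oxy]‑3‑methylbut‑1‑en‑1‑yl]‑2,6‑dimethyl‑6‑[(E)‑2‑[(triisopropylsilyl)oxy]ethenyl]cyclohex‑2‑en‑1‑ol, via vinyllithium 18 (not isolated)
Conditions: 17, t‑BuLi (2.0 equiv), Et2O, −78 °C; then 13, THF, −78 → −50 °C; H2O
Reagents that add atoms: none
Why: Iodine–lithium exchange with retention of alkene geometry, then 1,2‑addition to the enone from the face opposite both the OTBS and the silyloxyvinyl group (syn to the small methyl), which gives the (1S) carbinol with the two alkenyl groups trans.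

**Step 12**
Reactants: 19 (1S,5R,6R)‑5‑[(tert‑butyldimethylsilyl)oxy]‑1‑[(1E,3R)‑4‑[(tert‑butyldimethylsilyl)oxy]‑3‑methylbut‑1‑en‑1‑yl]‑2,6‑dimethyl‑6‑[(E)‑2‑[(triisopropylsilyl)oxy]ethenyl]cyclohex‑2‑en‑1‑ol
Product: 22 (2Z,5R,6E,8S,9S)‑5‑[(tert‑butyldimethylsilyl)oxy]‑9‑[(2R)‑1‑[(tert‑butyldimethylsilyl)oxy]propan‑2‑yl]‑2,6‑dimethyl‑8‑[(triisopropylsilyl)oxy]cyclodeca‑2,6‑dien‑1‑one, via potassium alkoxide 20 (not isolated), via potassium enolate 21 (not isolated)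
Conditions: KH (3 equiv), 18‑crown‑6 (3 equiv), THF, 0 → 25 °C; then AcOH, THF, −78 °C
Reagents that add atoms: none
Why: Anionic oxy‑Cope rearrangement in which the trans‑dialkenyl alkoxide can react only through the chair with both (E)‑alkene substituents equatorial, so cleavage of C1–C6 and bonding of the two alkene termini relays the C6 chirality into the trans‑disposed 8S and 9S centres, creates the (6E)‑alkene and leaves the old ring alkene as the (2Z)‑enone.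

**Step 13**
Reactants: 22 (2Z,5R,6E,8S,9S)‑5‑[(tert‑butyldimethylsilyl)oxy]‑9‑[(2R)‑1‑[(tert‑butyldimethylsilyl)oxy]propan‑2‑yl]‑2,6‑dimethyl‑8‑[(triisopropylsilyl)oxy]cyclodeca‑2,6‑dien‑1‑one
Product: 23 (2Z,5R,6E,8S,9S)‑5‑[(tert‑butyldimethylsilyl)oxy]‑9‑[(2R)‑1‑hydroxypropan‑2‑yl]‑2,6‑dimethyl‑8‑[(triisopropylsilyl)oxy]cyclodeca‑2,6‑dien‑1‑one
Conditions: HF·pyridine, pyridine, THF, 0 °C
Reagents that add atoms: none
Why: Selective desilylation; the primary TBS ether is cleaved much faster than the secondary allylic TBS and TIPS ethers under buffered fluoride, so no keto‑diol capable of internal ketalisation is ever formed.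

**Step 14**
Reactants: 23 (2Z,5R,6E,8S,9S)‑5‑[(tert‑butyldimethylsilyl)oxy]‑9‑[(2R)‑1‑hydroxypropan‑2‑yl]‑2,6‑dimethyl‑8‑[(triisopropylsilyl)oxy]cyclodeca‑2,6‑dien‑1‑one
Product: 25 (2R)‑2‑[(1S,2S,3E,5R,7Z)‑5‑[(tert‑butyldimethylsilyl)oxy]‑4,8‑dimethyl‑9‑oxo‑2‑[(triisopropylsilyl)oxy]cyclodeca‑3,7‑dien‑1‑yl]propanoic acid, via aldehyde 24 (not isolated)
Conditions: TEMPO (0.2 equiv), PhI(OAc)2 (2.5 equiv), MeCN/pH 7 aqueous buffer, 25 °C
Reagents that add atoms: water O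
Why: Oxoammonium (TEMPO/PhI(OAc)2) oxidation of the primary alcohol through the aldehyde hydrate to the acid under near‑neutral conditions that do not epimerise the α‑methyl centre or touch the enone.

**Step 15**
Reactants: 25 (2R)‑2‑[(1S,2S,3E,5R,7Z)‑5‑[(tert‑butyldimethylsilyl)oxy]‑4,8‑dimethyl‑9‑oxo‑2‑[(triisopropylsilyl)oxy]cyclodeca‑3,7‑dien‑1‑yl]propanoic acid
Product: 27 (3R,3aS,6Z,9R,10E,11aS)‑9‑hydroxy‑3,6,10‑trimethyl‑3,3a,4,8,9,11a‑hexahydrocyclodeca[b]furan‑2,5‑dione, via dihydroxy acid 26 (not isolated)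
Conditions: 48 % aq. HF, MeCN, 0 → 25 °C
Reagents that add atoms: none
Why: Global desilylation, after which the liberated γ‑hydroxy acid closes spontaneously (acid‑catalysed lactonisation) to the trans‑fused γ‑lactone with all three lactone stereocentres already fixed.

**Step 16**
Reactants: 27 (3R,3aS,6Z,9R,10E,11aS)‑9‑hydroxy‑3,6,10‑trimethyl‑3,3a,4,8,9,11a‑hexahydrocyclodeca[b]furan‑2,5‑dione; 28 (R)‑2‑methylbutanoic acid
Product: 29 (3R,3aS,6Z,9S,10E,11aS)‑3,6,10‑trimethyl‑2,5‑dioxo‑2,3,3a,4,5,8,9,11a‑octahydrocyclodeca[b]furan‑9‑yl (2R)‑2‑methylbutanoate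
Conditions: PPh3, DIAD, toluene, 0 → 25 °C
Reagents that add atoms: none
Why: Mitsunobu esterification; SN2 attack of the carboxylate on the oxyphosphonium inverts the (9R) carbinol to the required (9S) ester in the same step that installs the acyl group, and the acid's own stereocentre is not involved.

**Step 17**
Reactants: 29 (3R,3aS,6Z,9S,10E,11aS)‑3,6,10‑trimethyl‑2,5‑dioxo‑2,3,3a,4,5,8,9,11a‑octahydrocyclodeca[b]furan‑9‑yl (2R)‑2‑methylbutanoate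
Product: 30 CNP0276536.1, (3R,3aS,5S,6Z,9S,10E,11aS)‑5‑hydroxy‑3,6,10‑trimethyl‑2‑oxo‑2,3,3a,4,5,8,9,11a‑octahydrocyclodeca[b]furan‑9‑yl (2R)‑2‑methylbutanoate
Conditions: (R)‑2‑methyl‑CBS‑oxazaborolidine (0.5 equiv), catecholborane, toluene, −78 °C
Reagents that add atoms: none
Why: Corey–Bakshi–Shibata reduction; the (R)‑catalyst treats the α‑methylated alkenyl side of the enone as the large group and delivers hydride 1,2 to give the (5S) allylic alcohol under reagent control, leaving lactone, ester and alkenes untouched.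

**Compound list**
1 | (R)‑(−)‑carvone | O=C1C(C)=CC[C@@H](C(C)=C)C1 | starting material
2 | methoxy hydroperoxide (not isolated): (5R)‑5‑(1‑hydroperoxy‑1‑methoxyethyl)‑2‑methylcyclohex‑2‑en‑1‑one | O=C1C(C)=CC[C@@H](C(C)(OC)OO)C1 | intermediate
3 | peracetate (not isolated): (5R)‑5‑[1‑(acetylperoxy)‑1‑methoxyethyl]‑2‑methylcyclohex‑2‑en‑1‑one | O=C1C(C)=CC[C@@H](C(C)(OC)OOC(C)=O)C1 | intermediate
4 | (R)‑5‑acetoxy‑2‑methylcyclohex‑2‑en‑1‑one | O=C1C(C)=CC[C@@H](OC(C)=O)C1 | intermediate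
5 | (R)‑5‑hydroxy‑2‑methylcyclohex‑2‑en‑1‑one | O=C1C(C)=CC[C@@H](O)C1 | intermediate
6 | (R)‑5‑[(tert‑butyldimethylsilyl)oxy]‑2‑methylcyclohex‑2‑en‑1‑one | O=C1C(C)=CC[C@@H](O[Si](C)(C)C(C)(C)C)C1 | intermediate
7 | lithium enolate of 6 (not isolated): lithium (3R)‑3‑[(tert‑butyldimethylsilyl)oxy]‑6‑methylcyclohexa‑1,5‑dien‑1‑olate | [Li+].[O-]C1=C[C@H](O[Si](C)(C)C(C)(C)C)CC=C1C | intermediate
8 | (5R,6S)‑6‑allyl‑5‑[(tert‑butyldimethylsilyl)oxy]‑2‑methylcyclohex‑2‑en‑1‑one | O=C1C(C)=CC[C@@H](O[Si](C)(C)C(C)(C)C)[C@@H]1CC=C | intermediate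
9 | lithium enolate of 8 (not isolated): lithium (3R)‑2‑allyl‑3‑[(tert‑butyldimethylsilyl)oxy]‑6‑methylcyclohexa‑1,5‑dien‑1‑olate | [Li+].[O-]C1=C(CC=C)[C@H](O[Si](C)(C)C(C)(C)C)CC=C1C | intermediate
10 | (5R,6R)‑6‑allyl‑5‑[(tert‑butyldimethylsilyl)oxy]‑2,6‑dimethylcyclohex‑2‑en‑1‑one | O=C1C(C)=CC[C@@H](O[Si](C)(C)C(C)(C)C)[C@@]1(C)CC=C | intermediate
11 | diol (not isolated): (5R,6R)‑5‑[(tert‑butyldimethylsilyl)oxy]‑6‑(2,3‑dihydroxypropyl)‑2,6‑dimethylcyclohex‑2‑en‑1‑one, both carbinol epimers | O=C1C(C)=CC[C@@H](O[Si](C)(C)C(C)(C)C)[C@@]1(C)CC(O)CO | intermediate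
12 | 2‑[(1R,6R)‑6‑[(tert‑butyldimethylsilyl)oxy]‑1,3‑dimethyl‑2‑oxocyclohex‑3‑en‑1‑yl]acetaldehyde | O=C1C(C)=CC[C@@H](O[Si](C)(C)C(C)(C)C)[C@@]1(C)CC=O | intermediate
13 | (5R,6R)‑5‑[(tert‑butyldimethylsilyl)oxy]‑2,6‑dimethyl‑6‑[(E)‑2‑[(triisopropylsilyl)oxy]ethenyl]cyclohex‑2‑en‑1‑one | O=C1C(C)=CC[C@@H](O[Si](C)(C)C(C)(C)C)[C@@]1(C)/C=C/O[Si](C(C)C)(C(C)C)C(C)C | intermediate
14 | methyl (S)‑3‑hydroxy‑2‑methylpropanoate ((S)‑Roche ester) | COC(=O)[C@@H](C)CO | starting material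
15 | methyl (S)‑3‑[(tert‑butyldimethylsilyl)oxy]‑2‑methylpropanoate | COC(=O)[C@@H](C)CO[Si](C)(C)C(C)(C)C | intermediate
16 | (S)‑3‑[(tert‑butyldimethylsilyl)oxy]‑2‑methylpropanal | O=C[C@@H](C)CO[Si](C)(C)C(C)(C)C | intermediate
17 | (R,E)‑tert‑butyl[(4‑iodo‑2‑methylbut‑3‑en‑1‑yl)oxy]dimethylsilane | I/C=C/[C@@H](C)CO[Si](C)(C)C(C)(C)C | intermediate
18 | vinyllithium (not isolated): [(1E,3R)‑4‑[(tert‑butyldimethylsilyl)oxy]‑3‑methylbut‑1‑en‑1‑yl]lithium | [Li]/C=C/[C@@H](C)CO[Si](C)(C)C(C)(C)C | intermediate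
19 | (1S,5R,6R)‑5‑[(tert‑butyldimethylsilyl)oxy]‑1‑[(1E,3R)‑4‑[(tert‑butyldimethylsilyl)oxy]‑3‑methylbut‑1‑en‑1‑yl]‑2,6‑dimethyl‑6‑[(E)‑2‑[(triisopropylsilyl)oxy]ethenyl]cyclohex‑2‑en‑1‑ol | O[C@@]1(/C=C/[C@@H](C)CO[Si](C)(C)C(C)(C)C)C(C)=CC[C@@H](O[Si](C)(C)C(C)(C)C)[C@@]1(C)/C=C/O[Si](C(C)C)(C(C)C)C(C)C | intermediate
20 | potassium alkoxide of 19 (not isolated) | [K+].[O-][C@@]1(/C=C/[C@@H](C)CO[Si](C)(C)C(C)(C)C)C(C)=CC[C@@H](O[Si](C)(C)C(C)(C)C)[C@@]1(C)/C=C/O[Si](C(C)C)(C(C)C)C(C)C | intermediate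
21 | potassium enolate of 22 (not isolated; enolate geometry not specified) | [K+].[O-]C1=C[C@@H]([C@@H](C)CO[Si](C)(C)C(C)(C)C)[C@H](O[Si](C(C)C)(C(C)C)C(C)C)/C=C(\C)/[C@H](O[Si](C)(C)C(C)(C)C)C/C=C1/C | intermediate
22 | (2Z,5R,6E,8S,9S)‑5‑[(tert‑butyldimethylsilyl)oxy]‑9‑[(2R)‑1‑[(tert‑butyldimethylsilyl)oxy]propan‑2‑yl]‑2,6‑dimethyl‑8‑[(triisopropylsilyl)oxy]cyclodeca‑2,6‑dien‑1‑one | O=C1C[C@@H]([C@@H](C)CO[Si](C)(C)C(C)(C)C)[C@H](O[Si](C(C)C)(C(C)C)C(C)C)/C=C(\C)/[C@H](O[Si](C)(C)C(C)(C)C)C/C=C1/C | intermediate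
23 | (2Z,5R,6E,8S,9S)‑5‑[(tert‑butyldimethylsilyl)oxy]‑9‑[(2R)‑1‑hydroxypropan‑2‑yl]‑2,6‑dimethyl‑8‑[(triisopropylsilyl)oxy]cyclodeca‑2,6‑dien‑1‑one | O=C1C[C@@H]([C@@H](C)CO)[C@H](O[Si](C(C)C)(C(C)C)C(C)C)/C=C(\C)/[C@H](O[Si](C)(C)C(C)(C)C)C/C=C1/C | intermediate
24 | aldehyde (not isolated): (2R)‑2‑[(1S,2S,3E,5R,7Z)‑5‑[(tert‑butyldimethylsilyl)oxy]‑4,8‑dimethyl‑9‑oxo‑2‑[(triisopropylsilyl)oxy]cyclodeca‑3,7‑dien‑1‑yl]propanal | O=C1C[C@@H]([C@@H](C)C=O)[C@H](O[Si](C(C)C)(C(C)C)C(C)C)/C=C(\C)/[C@H](O[Si](C)(C)C(C)(C)C)C/C=C1/C | intermediate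
25 | (2R)‑2‑[(1S,2S,3E,5R,7Z)‑5‑[(tert‑butyldimethylsilyl)oxy]‑4,8‑dimethyl‑9‑oxo‑2‑[(triisopropylsilyl)oxy]cyclodeca‑3,7‑dien‑1‑yl]propanoic acid | O=C1C[C@@H]([C@@H](C)C(=O)O)[C@H](O[Si](C(C)C)(C(C)C)C(C)C)/C=C(\C)/[C@H](O[Si](C)(C)C(C)(C)C)C/C=C1/C | intermediate
26 | dihydroxy acid (not isolated): (2R)‑2‑[(1S,2S,3E,5R,7Z)‑2,5‑dihydroxy‑4,8‑dimethyl‑9‑oxocyclodeca‑3,7‑dien‑1‑yl]propanoic acid | O=C1C[C@@H]([C@@H](C)C(=O)O)[C@H](O)/C=C(\C)/[C@H](O)C/C=C1/C | intermediate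
27 | (3R,3aS,6Z,9R,10E,11aS)‑9‑hydroxy‑3,6,10‑trimethyl‑3,3a,4,8,9,11a‑hexahydrocyclodeca[b]furan‑2,5‑dione | O=C1C[C@H]2[C@@H](C)C(=O)O[C@@H]2/C=C(\C)/[C@H](O)C/C=C1/C | intermediate
28 | (R)‑2‑methylbutanoic acid | CC[C@@H](C)C(=O)O | starting material
29 | (3R,3aS,6Z,9S,10E,11aS)‑3,6,10‑trimethyl‑2,5‑dioxo‑2,3,3a,4,5,8,9,11a‑octahydrocyclodeca[b]furan‑9‑yl (2R)‑2‑methylbutanoate | O=C1C[C@H]2[C@@H](C)C(=O)O[C@@H]2/C=C(\C)/[C@@H](OC(=O)[C@H](C)CC)C/C=C1/C | intermediate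
30 | CNP0276536.1, (3R,3aS,5S,6Z,9S,10E,11aS)‑5‑hydroxy‑3,6,10‑trimethyl‑2‑oxo‑2,3,3a,4,5,8,9,11a‑octahydrocyclodeca[b]furan‑9‑yl (2R)‑2‑methylbutanoate | O[C@H]1C[C@H]2[C@@H](C)C(=O)O[C@@H]2/C=C(\C)/[C@@H](OC(=O)[C@H](C)CC)C/C=C1/C | target

**Totals**
Total step count: 17. Longest linear sequence: 14 steps (steps 1–7 and 11–17, from (R)‑carvone); the Roche ester branch is steps 8–10.

**Three steps most likely to fail**

Step 11 (addition of the alkenyllithium to the hindered α‑quaternary enone; yield and facial selectivity). Fallback: bring the side chain in as an alkyne and make the (E)‑alkene afterwards. Setting out from 16, Ohira–Bestmann homologation (dimethyl (1‑diazo‑2‑oxopropyl)phosphonate, K2CO3, MeOH) gives (R)‑tert‑butyldimethyl[(2‑methylbut‑3‑yn‑1‑yl)oxy]silane F1. Its lithium acetylide (n‑BuLi, THF, −78 °C), a slimmer and less basic nucleophile, adds to ketone 13 from the same face to give the propargylic alcohol F2. Alkoxide‑directed trans‑hydroalumination with Red‑Al (THF, 0 °C) then gives the (E)‑allylic alcohol, and the route is rejoined at 19.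

Step 12 (anionic oxy‑Cope; possible retro‑addition of the alkoxide, loss of OTBS from the enolate, or a sluggish enol‑ether terminus). Fallback: leave the anionic manifold. Setting out from 19, N‑(trimethylsilyl)imidazole converts the tertiary alcohol into the trimethylsilyl ether of 19 F3. Heating it (degassed toluene, a little BSA as acid scavenger, sealed tube, about 150 °C) runs the neutral siloxy‑Cope rearrangement through the same chair to the ring‑expanded trimethylsilyl dienol ether F4. Methanolysis of the enol ether (K2CO3, MeOH, 0 °C) comes back to the route at 22.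

Step 16 (Mitsunobu inversion of a hindered allylic alcohol with a weakly acidic, α‑branched acid; elimination or SN2′ may compete). Fallback: separate inversion from acylation. Setting out from 27, Mitsunobu reaction with the far more acidic chloroacetic acid (PPh3, DIAD, toluene) gives the inverted chloroacetate F5. Thiourea and NaHCO3 (EtOH/THF, 40 °C) remove the chloroacetyl group without opening the lactone and give the (9S)‑alcohol F6. Steglich esterification of F6 with 28 (DCC, DMAP, CH2Cl2, 0 °C) comes back to the route at 29.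

**Further compounds**
F1 | step 11 | (R)‑tert‑butyldimethyl[(2‑methylbut‑3‑yn‑1‑yl)oxy]silane | C#C[C@@H](C)CO[Si](C)(C)C(C)(C)C
F2 | step 11 | propargylic alcohol: (5R,6R)‑5‑[(tert‑butyldimethylsilyl)oxy]‑1‑[(3R)‑4‑[(tert‑butyldimethylsilyl)oxy]‑3‑methylbut‑1‑yn‑1‑yl]‑2,6‑dimethyl‑6‑[(E)‑2‑[(triisopropylsilyl)oxy]ethenyl]cyclohex‑2‑en‑1‑ol (carbinol configured as in 19) | O[C@@]1(C#C[C@@H](C)CO[Si](C)(C)C(C)(C)C)C(C)=CC[C@@H](O[Si](C)(C)C(C)(C)C)[C@@]1(C)/C=C/O[Si](C(C)C)(C(C)C)C(C)C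
F3 | step 12 | trimethylsilyl ether of 19 | C[Si](C)(C)O[C@@]1(/C=C/[C@@H](C)CO[Si](C)(C)C(C)(C)C)C(C)=CC[C@@H](O[Si](C)(C)C(C)(C)C)[C@@]1(C)/C=C/O[Si](C(C)C)(C(C)C)C(C)C
F4 | step 12 | trimethylsilyl dienol ether of 22 (enol geometry not specified) | C[Si](C)(C)OC1=C[C@@H]([C@@H](C)CO[Si](C)(C)C(C)(C)C)[C@H](O[Si](C(C)C)(C(C)C)C(C)C)/C=C(\C)/[C@H](O[Si](C)(C)C(C)(C)C)C/C=C1/C
F5 | step 16 | (3R,3aS,6Z,9S,10E,11aS)‑3,6,10‑trimethyl‑2,5‑dioxo‑2,3,3a,4,5,8,9,11a‑octahydrocyclodeca[b]furan‑9‑yl chloroacetate | O=C1C[C@H]2[C@@H](C)C(=O)O[C@@H]2/C=C(\C)/[C@@H](OC(=O)CCl)C/C=C1/C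
F6 | step 16 | (3R,3aS,6Z,9S,10E,11aS)‑9‑hydroxy‑3,6,10‑trimethyl‑3,3a,4,8,9,11a‑hexahydrocyclodeca[b]furan‑2,5‑dione | O=C1C[C@H]2[C@@H](C)C(=O)O[C@@H]2/C=C(\C)/[C@@H](O)C/C=C1/C
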